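**Assumption:** the target has no stereocentre and no configurationally stable axis, so it is achiral and needs no enantiocontrol; the free hydrogen sulfate is made as drawn, and the three aromatic starting materials are taken as commercial.

## Retrosynthetic overview

1. Target ⇒ free phenol (sulfation last) ⇒ its methyl ether (BBr3).
2. Key disconnection: the central-ring C–O bond to the sulfated ring, made by phenoxide ring-opening of a tetrabrominated, oxygen-bridged cyclic diaryliodonium salt; the same event leaves the iodine as the aryl iodide of the target (new step).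
3. Cyclic iodonium ⇒ mCPBA/TfOH oxidative cyclisation of a 2-iodo diaryl ether ⇒ 2,3,4-tribromo-6-iodophenol + bis(4-bromophenyl)iodonium triflate; the phenol ⇒ 5-bromo-2-iodophenol by dibromination.
4. Phenoxide partner ⇒ 4-bromoguaiacol by ortho-bromination.
5. Ring order: all three benzene rings are bought; the only ring made is the transient iodaoxinium ring (step 3), opened again in step 5.

## Route

Step 1
Reactants: 1 5-bromo-2-iodophenol
Product: 2 2,3,4-tribromo-6-iodophenol
Conditions: NBS (2.05 equiv), MeCN, 0 °C → rt, dark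
Reagents that add atoms: N-bromosuccinimide, O=C1CCC(=O)N1Br
Why: Electrophilic aromatic bromination (SEAr) of a phenol, in which OH (ortho/para) and the C5 bromine (ortho) both direct to C4 and C6, the only open activated sites, and with NBS held to two equivalents C–H substitution should outrun ipso attack at C–I.

Step 2
Reactants: 2 2,3,4-tribromo-6-iodophenol; 3 bis(4-bromophenyl)iodonium trifluoromethanesulfonate
Product: 5 1,2,3-tribromo-4-(4-bromophenoxy)-5-iodobenzene, via potassium 2,3,4-tribromo-6-iodophenoxide 4 (not isolated)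
Conditions: t-BuOK (1.1 equiv), THF, 0 °C; then 3 (1.2 equiv), 0 → 60 °C
Reagents that add atoms: potassium tert-butoxide, CC(C)(C)[O-].[K+] (its K is held only by 4)
Why: Metal-free O-arylation of a phenoxide with a symmetric diaryliodonium salt (ligand coupling at a T-shaped λ3-iodane), which tolerates 2,6-dihalophenoxides and, needing no copper or palladium, leaves every C–Br bond and the C–I bond alone.

Step 3
Reactants: 5 1,2,3-tribromo-4-(4-bromophenoxy)-5-iodobenzene
Product: 7 1,2,3,7-tetrabromodibenzo[b,e][1,4]iodaoxin-5-ium trifluoromethanesulfonate, via hydroxy(triflyloxy)-λ3-iodane 6 (not isolated)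
Conditions: mCPBA (1.5 equiv), TfOH (3 equiv), CH2Cl2, 0 → 40 °C; precipitate with Et2O
Reagents that add atoms: trifluoromethanesulfonic acid, OS(=O)(=O)C(F)(F)F (triflate of 6 and 7); mCPBA, OOC(=O)c1cccc(Cl)c1 (the OH oxygen of 6 only, lost as water on ring closure)
Why: One-pot oxidation of the aryl iodide to the Koser-type ArI(OH)OTf 6 followed by intramolecular SEAr at the carbon ortho to the ether oxygen of the 4-bromophenoxy ring (para is blocked by Br), the standard mCPBA/TfOH synthesis of cyclic diaryliodonium triflates, here closing the six-membered iodaoxinium ring.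

Step 4
Reactants: 8 4-bromo-2-methoxyphenol
Product: 9 2,4-dibromo-6-methoxyphenol
Conditions: NBS (1.0 equiv), i-Pr2NH (10 mol %), CH2Cl2, 0 °C → rt
Reagents that add atoms: N-bromosuccinimide, O=C1CCC(=O)N1Br
Why: Amine-catalysed ortho-selective SEAr bromination of a para-blocked phenol, in which the amine catalyst relays Br+ to C6 next to the hydrogen-bonded OH and not to C5 para to OMe.

Step 5
Reactants: 7 1,2,3,7-tetrabromodibenzo[b,e][1,4]iodaoxin-5-ium trifluoromethanesulfonate; 9 2,4-dibromo-6-methoxyphenol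
Product: 12 1,2,3-tribromo-4-(4-bromo-2-iodophenoxy)-5-(2,4-dibromo-6-methoxyphenoxy)benzene, via potassium 2,4-dibromo-6-methoxyphenoxide 10 (not isolated), via aryloxy-λ3-iodane 11 (not isolated)
Conditions: 9 (1.15 equiv), t-BuOK (1.10 equiv), THF, 0 °C; add 7, rt; exchange solvent to PhCl, 90 °C, Ar, dark
Reagents that add atoms: potassium tert-butoxide, CC(C)(C)[O-].[K+] (its K is held only by 10)
Why: Proposed new method: regioselective, transition-metal-free ring-opening O-arylation of an unsymmetrical oxygen-bridged cyclic diaryliodonium salt by a phenoxide, in which anion exchange gives the T-shaped aryloxy-λ3-iodane 11 and reductive ligand coupling (SNAr-like ipso attack through a three-centre-four-electron transition state) should occur at C4a of the tribromo ring, because that ring is much more electron-poor (Br meta, para and meta to the C–I carbon, Σσ ≈ 1.0, against one meta Br, σ ≈ 0.4, on the other ring) and better carries the developing negative charge, so the I–C4a bond breaks, the central-ring C–O bond to the methoxy ring forms and the iodine stays on the bromophenoxy ring ortho to the ether oxygen as in the target, while the weakly basic phenoxide (pKa ≈ 7, base kept below the phenol) avoids aryne formation at the acidic H-4; the closest known reaction types are the metal-free O-arylation of phenols with acyclic diaryliodonium salts and the nucleophilic ring-opening of dibenziodolium salts.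

Step 6
Reactants: 12 1,2,3-tribromo-4-(4-bromo-2-iodophenoxy)-5-(2,4-dibromo-6-methoxyphenoxy)benzene
Product: 14 3,5-dibromo-2-[3,4,5-tribromo-2-(4-bromo-2-iodophenoxy)phenoxy]phenol, via aryloxydibromoborane 13 (not isolated)
Conditions: BBr3 (3 equiv), CH2Cl2, −78 → 0 °C; then H2O
Reagents that add atoms: boron tribromide, BrB(Br)Br (B and Br of 13 only; none stays in 14)
Why: BBr3 demethylation of an aryl methyl ether (O–B complexation, SN2 loss of MeBr, hydrolysis of the aryloxyborane), which does not touch diaryl ether, C–Br or C–I bonds.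

Step 7
Reactants: 14 3,5-dibromo-2-[3,4,5-tribromo-2-(4-bromo-2-iodophenoxy)phenoxy]phenol
Product: 16 3,5-dibromo-2-[3,4,5-tribromo-2-(4-bromo-2-iodophenoxy)phenoxy]phenyl hydrogen sulfate (bromoiesol B sulfate), via pyridinium aryl sulfate 15 (not isolated)
Conditions: SO3·pyridine (5 equiv), pyridine, 50 °C; then Dowex 50W (H+ form), MeOH–H2O, 0 °C; lyophilise cold
Reagents that add atoms: sulfur trioxide–pyridine complex, [O-]S(=O)(=O)[n+]1ccccc1 (SO3 in 15 and 16; pyridinium in 15 only)
Why: O-sulfation of the only free phenol with an SO3–amine complex gives the pyridinium aryl sulfate, and cold H+-resin exchange releases the hydrogen sulfate drawn in the target.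

## Compound list

1 | 5-bromo-2-iodophenol | Oc1cc(Br)ccc1I | starting material
2 | 2,3,4-tribromo-6-iodophenol | Oc1c(Br)c(Br)c(Br)cc1I | intermediate
3 | bis(4-bromophenyl)iodonium trifluoromethanesulfonate | Brc1ccc([I+]c2ccc(Br)cc2)cc1.[O-]S(=O)(=O)C(F)(F)F | starting material
4 | potassium 2,3,4-tribromo-6-iodophenoxide | [K+].[O-]c1c(Br)c(Br)c(Br)cc1I | intermediate
5 | 1,2,3-tribromo-4-(4-bromophenoxy)-5-iodobenzene | Brc1ccc(Oc2c(Br)c(Br)c(Br)cc2I)cc1 | intermediate
6 | [3,4,5-tribromo-2-(4-bromophenoxy)phenyl](hydroxy)-λ3-iodanyl trifluoromethanesulfonate | OI(OS(=O)(=O)C(F)(F)F)c1cc(Br)c(Br)c(Br)c1Oc1ccc(Br)cc1 | intermediate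
7 | 1,2,3,7-tetrabromodibenzo[b,e][1,4]iodaoxin-5-ium trifluoromethanesulfonate | Brc1ccc2Oc3c(Br)c(Br)c(Br)cc3[I+]c2c1.[O-]S(=O)(=O)C(F)(F)F | intermediate
8 | 4-bromo-2-methoxyphenol | COc1cc(Br)ccc1O | starting material
9 | 2,4-dibromo-6-methoxyphenol | COc1cc(Br)cc(Br)c1O | intermediate
10 | potassium 2,4-dibromo-6-methoxyphenoxide | COc1cc(Br)cc(Br)c1[O-].[K+] | intermediate
11 | 1,2,3,7-tetrabromo-5-(2,4-dibromo-6-methoxyphenoxy)-5H-5λ3-dibenzo[b,e][1,4]iodaoxine | COc1cc(Br)cc(Br)c1OI1c2cc(Br)ccc2Oc2c(Br)c(Br)c(Br)cc21 | intermediate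
12 | 1,2,3-tribromo-4-(4-bromo-2-iodophenoxy)-5-(2,4-dibromo-6-methoxyphenoxy)benzene | COc1cc(Br)cc(Br)c1Oc1cc(Br)c(Br)c(Br)c1Oc1ccc(Br)cc1I | intermediate
13 | dibromo{3,5-dibromo-2-[3,4,5-tribromo-2-(4-bromo-2-iodophenoxy)phenoxy]phenoxy}borane | BrB(Br)Oc1cc(Br)cc(Br)c1Oc1cc(Br)c(Br)c(Br)c1Oc1ccc(Br)cc1I | intermediate
14 | 3,5-dibromo-2-[3,4,5-tribromo-2-(4-bromo-2-iodophenoxy)phenoxy]phenol | Oc1cc(Br)cc(Br)c1Oc1cc(Br)c(Br)c(Br)c1Oc1ccc(Br)cc1I | intermediate
15 | pyridinium 3,5-dibromo-2-[3,4,5-tribromo-2-(4-bromo-2-iodophenoxy)phenoxy]phenyl sulfate | [O-]S(=O)(=O)Oc1cc(Br)cc(Br)c1Oc1cc(Br)c(Br)c(Br)c1Oc1ccc(Br)cc1I.c1cc[nH+]cc1 | intermediate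
16 | 3,5-dibromo-2-[3,4,5-tribromo-2-(4-bromo-2-iodophenoxy)phenoxy]phenyl hydrogen sulfate (bromoiesol B sulfate) | O=S(=O)(O)Oc1cc(Br)cc(Br)c1Oc1cc(Br)c(Br)c(Br)c1Oc1ccc(Br)cc1I | target

## Step count and risks

Total step count: 7.
Longest linear sequence: 6 steps (steps 1, 2, 3, 5, 6, 7); step 4 is a one-step side branch.

**Step 5 (proposed new step).** The risks are a sluggish ring-opening of the six-membered iodonium, attack at the wrong C–I carbon (giving the isomer with iodine left on the tribromo ring), or an aryne path. The regiochemistry of 12 is to be checked by HMBC or X-ray. The fallback uses only known chemistry, sets out from 8 and comes back to the route at 14. Compound 8 is brominated twice (Br2, 2.1 equiv, AcOH, rt; the sites para to OMe and ortho to OH) to 2,3,4-tribromo-6-methoxyphenol F1. SNAr of F1 on commercial 4-bromo-1-fluoro-2-nitrobenzene (K2CO3, DMF, 80 °C) gives 1,2,3-tribromo-4-(4-bromo-2-nitrophenoxy)-5-methoxybenzene F2. Fe/NH4Cl (EtOH–H2O, 70 °C) reduces it to 5-bromo-2-(2,3,4-tribromo-6-methoxyphenoxy)aniline F3. Diazotisation (t-BuONO, p-TsOH·H2O, MeCN) gives 5-bromo-2-(2,3,4-tribromo-6-methoxyphenoxy)benzenediazonium tosylate F4, and KI turns it into 1,2,3-tribromo-4-(4-bromo-2-iodophenoxy)-5-methoxybenzene F5. BBr3 (CH2Cl2, −78 → 0 °C) frees 3,4,5-tribromo-2-(4-bromo-2-iodophenoxy)phenol F6. SNAr of F6 on commercial 3,5-dibromo-2-fluorobenzaldehyde (K2CO3, DMF, 90 °C) gives 3,5-dibromo-2-[3,4,5-tribromo-2-(4-bromo-2-iodophenoxy)phenoxy]benzaldehyde F7. Baeyer–Villiger oxidation (mCPBA, NaHCO3, CH2Cl2) gives 3,5-dibromo-2-[3,4,5-tribromo-2-(4-bromo-2-iodophenoxy)phenoxy]phenyl formate F8, and methanolysis (K2CO3 cat., MeOH) gives 14, which goes on to step 7.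

**Step 3 (oxidative cyclisation).** The electron-poor, flanked aryl iodide may resist oxidation, or the bromine-deactivated ring may close slowly. The fallback changes the way the iodonium C–I bond is made, to the classical diazonium route to cyclic iodonium salts; it sets out from 2 and comes back at 7. SNAr of 2 on 4-bromo-1-fluoro-2-nitrobenzene (K2CO3, DMF, 70 °C) gives 1,2,3-tribromo-4-(4-bromo-2-nitrophenoxy)-5-iodobenzene F9. Fe/NH4Cl reduces it to 5-bromo-2-(2,3,4-tribromo-6-iodophenoxy)aniline F10. Diazotisation (t-BuONO, TfOH, MeCN, 0 °C) gives 5-bromo-2-(2,3,4-tribromo-6-iodophenoxy)benzenediazonium triflate F11. Warming to 60 °C expels N2 and the neighbouring aryl iodide traps the aryl cation to close the ring as 7; both ortho positions of the iodo ring are substituted, so dibenzofuran formation is blocked.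

**Step 1 (dibromination of an iodophenol).** The risks are ipso bromodeiodination and a slow second bromination at the flanked C6. The fallback brings the iodine in last; it sets out from 3 and comes back at 5, bypassing 2. Commercial 5-bromo-2-nitrophenol is dibrominated (Br2, NaOAc, AcOH, 50 °C; OH, NO2 and Br all direct to C4 and C6) to 2,3,4-tribromo-6-nitrophenol F12. Its potassium salt is arylated with 3 (t-BuOK, THF, 60 °C) to 1,2,3-tribromo-4-(4-bromophenoxy)-5-nitrobenzene F13. Fe/NH4Cl gives 3,4,5-tribromo-2-(4-bromophenoxy)aniline F14. Diazotisation (t-BuONO, p-TsOH·H2O, MeCN) gives 3,4,5-tribromo-2-(4-bromophenoxy)benzenediazonium tosylate F15, and KI converts it into 5.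

## Further compounds

F1 | step 5 | 2,3,4-tribromo-6-methoxyphenol | COc1cc(Br)c(Br)c(Br)c1O
F2 | step 5 | 1,2,3-tribromo-4-(4-bromo-2-nitrophenoxy)-5-methoxybenzene | COc1cc(Br)c(Br)c(Br)c1Oc1ccc(Br)cc1[N+](=O)[O-]
F3 | step 5 | 5-bromo-2-(2,3,4-tribromo-6-methoxyphenoxy)aniline | COc1cc(Br)c(Br)c(Br)c1Oc1ccc(Br)cc1N
F4 | step 5 | 5-bromo-2-(2,3,4-tribromo-6-methoxyphenoxy)benzenediazonium 4-methylbenzenesulfonate | COc1cc(Br)c(Br)c(Br)c1Oc1ccc(Br)cc1[N+]#N.Cc1ccc(S(=O)(=O)[O-])cc1
F5 | step 5 | 1,2,3-tribromo-4-(4-bromo-2-iodophenoxy)-5-methoxybenzene | COc1cc(Br)c(Br)c(Br)c1Oc1ccc(Br)cc1I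
F6 | step 5 | 3,4,5-tribromo-2-(4-bromo-2-iodophenoxy)phenol | Oc1cc(Br)c(Br)c(Br)c1Oc1ccc(Br)cc1I
F7 | step 5 | 3,5-dibromo-2-[3,4,5-tribromo-2-(4-bromo-2-iodophenoxy)phenoxy]benzaldehyde | O=Cc1cc(Br)cc(Br)c1Oc1cc(Br)c(Br)c(Br)c1Oc1ccc(Br)cc1I
F8 | step 5 | 3,5-dibromo-2-[3,4,5-tribromo-2-(4-bromo-2-iodophenoxy)phenoxy]phenyl formate | O=COc1cc(Br)cc(Br)c1Oc1cc(Br)c(Br)c(Br)c1Oc1ccc(Br)cc1I
F9 | step 3 | 1,2,3-tribromo-4-(4-bromo-2-nitrophenoxy)-5-iodobenzene | O=[N+]([O-])c1cc(Br)ccc1Oc1c(Br)c(Br)c(Br)cc1I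
F10 | step 3 | 5-bromo-2-(2,3,4-tribromo-6-iodophenoxy)aniline | Nc1cc(Br)ccc1Oc1c(Br)c(Br)c(Br)cc1I
F11 | step 3 | 5-bromo-2-(2,3,4-tribromo-6-iodophenoxy)benzenediazonium trifluoromethanesulfonate | N#[N+]c1cc(Br)ccc1Oc1c(Br)c(Br)c(Br)cc1I.[O-]S(=O)(=O)C(F)(F)F
F12 | step 1 | 2,3,4-tribromo-6-nitrophenol | Oc1c(Br)c(Br)c(Br)cc1[N+](=O)[O-]
F13 | step 1 | 1,2,3-tribromo-4-(4-bromophenoxy)-5-nitrobenzene | O=[N+]([O-])c1cc(Br)c(Br)c(Br)c1Oc1ccc(Br)cc1
F14 | step 1 | 3,4,5-tribromo-2-(4-bromophenoxy)aniline | Nc1cc(Br)c(Br)c(Br)c1Oc1ccc(Br)cc1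
F15 | step 1 | 3,4,5-tribromo-2-(4-bromophenoxy)benzenediazonium 4-methylbenzenesulfonate | N#[N+]c1cc(Br)c(Br)c(Br)c1Oc1ccc(Br)cc1.Cc1ccc(S(=O)(=O)[O-])cc1
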